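**Plan**

- Retrosynthesis: the two acetates go back to silyl ethers and the two C–Br bonds at C11/C12 to C–O bonds of a trans-diol (double inversion). The cyclobutane bonds C5–C12 and C6–C11 are then cut (glyoxal plus a bifuran), then the C5–C6 bond (two butenolides), and last each butenolide (bromolactonisation of an allenoic acid made by an alkynoate aldol).
- Enabling feature: the C5–C6 bond between the two spiro carbons is the inter-ring bond of a 5,5'-dioxygenated 2,2'-bifuran, and C11/C12 (the CHBr carbons) are a two-carbon unit at the oxidation level of glyoxal.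
- Forward order: the two butenolide rings are made first, joined γ to γ, aromatised to the meso bis(silyloxy)bifuran, and the cyclobutane is closed last by a double vinylogous aldol with glyoxal.
- Stereochemistry: the side-chain carbinols come from one lipase resolution (the (S) alcohol for one half, the (R) alcohol for the other). The four ring stereocentres come from the chiral Lewis acid (absolute) and the substrate (relative) in the annulation, and the C–Br centres from SN2 inversion.

Key step: step 12

Assumption: the lipase is taken to acylate the (R)-alcohol, as expected when the larger carbinol substituent (the butenolide ring) outranks the smaller one (propyl); if the opposite were found, the two enantiomeric series would simply change places, since each is used once.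

**Route**

Step 1
Reactants: 1 ethyl but-2-ynoate; 2 butanal
Product: 3 ethyl 2-(1-hydroxybutyl)buta-2,3-dienoate (racemic)
Conditions: LDA, THF, −78 °C; then 2, −78 °C; AcOH quench at −78 °C
Reagents that add atoms: none
Why: γ-deprotonation of the 2-alkynoate gives a lithium cumulenolate that adds to the aldehyde through its α-carbon (deconjugative aldol), giving the 2-substituted allenoate; the carbinol centre forms racemic, which is wanted because both enantiomers are used.

Step 2
Reactants: 3 ethyl 2-(1-hydroxybutyl)buta-2,3-dienoate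
Product: 4 2-(1-hydroxybutyl)buta-2,3-dienoic acid (racemic)
Conditions: LiOH, THF/H2O, 0 °C; then 1 M HCl to pH 3
Reagents that add atoms: lithium hydroxide, [Li+].[OH-]
Why: ester saponification of an allenoate that is fully substituted at C2 and so cannot isomerise to the alkynoate should give the free acid needed for lactonisation.

Step 3
Reactants: 4 2-(1-hydroxybutyl)buta-2,3-dienoic acid
Product: 5 4-bromo-3-(1-hydroxybutyl)furan-2(5H)-one (racemic)
Conditions: NBS, K2CO3 (20 mol %), MeCN, 0 °C to rt
Reagents that add atoms: N-bromosuccinimide, O=C1CCC(=O)N1Br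
Why: electrophilic bromolactonisation of a 2,3-allenoic acid puts bromine on the central allene carbon while the carboxylate, a far better nucleophile than the neutral hydroxyl, closes 5-endo on the terminal CH2 to give the 4-bromobutenolide.

Step 4
Reactants: 5 4-bromo-3-(1-hydroxybutyl)furan-2(5H)-one (racemic)
Product: 6 4-bromo-3-[(1S)-1-hydroxybutyl]furan-2(5H)-one (unreacted enantiomer, recovered) and 7 (1R)-1-(4-bromo-2-oxo-2,5-dihydrofuran-3-yl)butyl acetate
Conditions: Burkholderia cepacia lipase (immobilised), vinyl acetate, MTBE, 30 °C, stopped near half conversion; chromatography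
Reagents that add atoms: vinyl acetate, CC(=O)OC=C
Why: lipase-catalysed kinetic resolution by enantioselective transesterification should acylate one carbinol enantiomer only, so the enzyme fixes the side-chain configuration and both halves of the racemate are kept.

Step 5
Reactants: 7 (1R)-1-(4-bromo-2-oxo-2,5-dihydrofuran-3-yl)butyl acetate
Product: 8 4-bromo-3-[(1R)-1-hydroxybutyl]furan-2(5H)-one
Conditions: HCl (1.25 M in MeOH, cat.), MeOH, rt
Reagents that add atoms: none
Why: acid-catalysed transesterification frees the alcohol without exposing the base-sensitive 4-bromobutenolide to alkoxide, and the carbinol centre is not touched.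

Step 6
Reactants: 6 4-bromo-3-[(1S)-1-hydroxybutyl]furan-2(5H)-one
Product: 9 4-bromo-3-[(1S)-1-(tert-butyldimethylsilyloxy)butyl]furan-2(5H)-one
Conditions: TBSOTf, 2,6-lutidine, CH2Cl2, −78 °C
Reagents that add atoms: tert-butyldimethylsilyl triflate, CC(C)(C)[Si](C)(C)OS(=O)(=O)C(F)(F)F
Why: silylation with a silyl triflate and a hindered, non-nucleophilic base protects the carbinol as an ether that, unlike an acetate, should not be expelled when the lactone is later enolised.

Step 7
Reactants: 8 4-bromo-3-[(1R)-1-hydroxybutyl]furan-2(5H)-one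
Product: 10 4-bromo-3-[(1R)-1-(tert-butyldimethylsilyloxy)butyl]furan-2(5H)-one
Conditions: TBSOTf, 2,6-lutidine, CH2Cl2, −78 °C
Reagents that add atoms: tert-butyldimethylsilyl triflate, CC(C)(C)[Si](C)(C)OS(=O)(=O)C(F)(F)F
Why: the same silyl ether formation as in step 6, on the enantiomeric alcohol.

Step 8
Reactants: 9 4-bromo-3-[(1S)-1-(tert-butyldimethylsilyloxy)butyl]furan-2(5H)-one
Product: 12 4,5-dibromo-3-[(1S)-1-(tert-butyldimethylsilyloxy)butyl]furan-2(5H)-one (C5 epimers), via silyloxyfuran 11 (not isolated)
Conditions: TMSOTf, Et3N, CH2Cl2, 0 °C; pentane extraction without purification; then NBS, THF, −78 °C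
Reagents that add atoms: N-bromosuccinimide, O=C1CCC(=O)N1Br
Why: soft enolisation to the 2-silyloxyfuran followed by electrophilic bromination of this silyl dienol ether at its γ-carbon (C5) should give the lactol-type bromide while avoiding radical attack on the side-chain C–H; the C5 configuration is of no consequence.

Step 9
Reactants: 10 4-bromo-3-[(1R)-1-(tert-butyldimethylsilyloxy)butyl]furan-2(5H)-one
Product: 13 4-bromo-3-[(1R)-1-(tert-butyldimethylsilyloxy)butyl]-2-(trimethylsilyloxy)furan
Conditions: TMSOTf, Et3N, CH2Cl2, 0 °C; pentane extraction, used crude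
Reagents that add atoms: trimethylsilyl triflate, C[Si](C)(C)OS(=O)(=O)C(F)(F)F
Why: soft enolisation (silyl triflate and amine) of the acidic γ-CH2 of a butenolide gives the aromatic 2-silyloxyfuran.

Step 10
Reactants: 12 4,5-dibromo-3-[(1S)-1-(tert-butyldimethylsilyloxy)butyl]furan-2(5H)-one; 13 4-bromo-3-[(1R)-1-(tert-butyldimethylsilyloxy)butyl]-2-(trimethylsilyloxy)furan
Product: 14 3,3'-dibromo-4-[(1S)-1-(tert-butyldimethylsilyloxy)butyl]-4'-[(1R)-1-(tert-butyldimethylsilyloxy)butyl]-2H,2'H-[2,2'-bifuran]-5,5'-dione (mixture at C2/C2')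
Conditions: AgOCOCF3, CH2Cl2, −78 to −30 °C, dark
Reagents that add atoms: none
Why: silver-assisted ionisation of the lactol-type bromide and capture by the γ-carbon of the silyloxyfuran (silver-promoted vinylogous alkylation of a 2-silyloxyfuran by an alkyl halide) should join one (S) and one (R) half; the two new centres are left uncontrolled because the next step erases them.

Step 11
Reactants: 14 the γ,γ'-linked bis-butenolide
Product: 15 meso 3,3'-dibromo-4-[(1S)-1-(tert-butyldimethylsilyloxy)butyl]-4'-[(1R)-1-(tert-butyldimethylsilyloxy)butyl]-5,5'-bis(trimethylsilyloxy)-2,2'-bifuran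
Conditions: TMSOTf, Et3N, CH2Cl2, 0 °C; pentane extraction under argon, used at once
Reagents that add atoms: trimethylsilyl triflate, C[Si](C)(C)OS(=O)(=O)C(F)(F)F
Why: double soft enolisation removes both γ-hydrogens and aromatises both rings, giving the meso bis(silyl ketene acetal) whose trimethylsilyl groups can later be removed selectively.

Step 12
Reactants: 15 the meso bis(trimethylsilyloxy)bifuran; 16 glyoxal (anhydrous monomer, freshly liberated from commercial glyoxal trimer dihydrate with P4O10 and condensed into CH2Cl2)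
Product: 19 (5R,6R,11R,12R)-4,10-dibromo-11,12-dihydroxy-3-[(1S)-1-(tert-butyldimethylsilyloxy)butyl]-9-[(1R)-1-(tert-butyldimethylsilyloxy)butyl]-1,7-dioxadispiro[4.0.4.2]dodeca-3,9-diene-2,8-dione, via mono-adduct aldehyde 17 (not isolated), via bis(trimethylsilyl) ether 18 (not isolated)
Conditions: Sc(OTf)3 (10 mol %), 2,6-bis(4-phenyl-4,5-dihydrooxazol-2-yl)pyridine (12 mol %, the enantiomer that delivers 19), 4 Å MS, CH2Cl2, −78 °C, simultaneous slow addition of 15 and 16 (0.005 M); then aq. citric acid/MeOH, 0 °C
Reagents that add atoms: none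
Why: Proposed new method: glyoxal is held two-point by the chiral trivalent-scandium complex, C2 of one furan (its γ-carbon) adds to a bound carbonyl through an open vinylogous Mukaiyama aldol transition state and the trimethylsilyl group passes to the aldolate oxygen to give the α-silyloxy aldehyde 17, in which the second silyloxyfuran sits on the new quaternary carbon and its C2' closes the ring on the aldehyde, silyl transfer again trapping the aldolate as 18 so that the strained ring cannot reopen by retro-aldol. The closest known reaction types are bis(oxazoline)–copper and pybox–scandium catalysed (vinylogous) Mukaiyama aldol additions of 2-silyloxyfurans and enol silanes to chelating glyoxylate and pyruvate esters, and acid-catalysed formal (2+2) annulations of silyl enol ethers. The one ring formed, the cyclobutane, arises in the second aldol by 4-exo-trig attack of C2' on the aldehyde carbon. The first spiro carbon and its carbinol neighbour are set by the catalyst, whose facial preference at the nucleophilic carbon leads to the same enantiomer whichever of the two enantiotopic furans reacts first (the sense must be found by experiment and the ligand enantiomer chosen accordingly), while the second spiro carbon and carbinol are set by the substrate during closure, the two C–Br flanks turning anti to each other and each new oxygen lying anti to the neighbouring bromovinyl carbon and cis to the neighbouring lactone oxygen, which gives the trans-diol. The step needs γ- over α-attack, secured because C2/C2' are the dienolate termini while the α-carbons carry the branched silyloxybutyl chains, and ring closure over a second intermolecular aldol, secured by the proximity of the second nucleophile and by slow addition at high dilution. A redox-inert Lewis acid is chosen because the electron-rich bifuran would be oxidised by one-electron acceptors such as divalent copper salts, and the trimethylsilyl ethers of the new carbinols are cleaved by the mild acid work-up while the tert-butyldimethylsilyl ethers remain.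

Step 13
Reactants: 19 the dispiro trans-diol
Product: 20 the (5R,6R,11R,12R)-11,12-bis(trifluoromethanesulfonate) of 19
Conditions: Tf2O, pyridine, CH2Cl2, −30 to 0 °C; used crude
Reagents that add atoms: triflic anhydride, O=S(=O)(OS(=O)(=O)C(F)(F)F)C(F)(F)F
Why: sulfonylation of both secondary hydroxyls under weakly basic conditions forms no free alkoxide that could trigger retro-aldol opening of the cyclobutane, and the carbinol configurations are retained.

Step 14
Reactants: 20 the bis(triflate)
Product: 21 (5S,6S,11R,12R)-4,10,11,12-tetrabromo-3-[(1S)-1-(tert-butyldimethylsilyloxy)butyl]-9-[(1R)-1-(tert-butyldimethylsilyloxy)butyl]-1,7-dioxadispiro[4.0.4.2]dodeca-3,9-diene-2,8-dione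
Conditions: LiBr, acetone, 0 °C to rt
Reagents that add atoms: lithium bromide, [Li+].[Br-]
Why: twofold SN2 displacement of triflate by bromide with inversion at C11 and C12 should turn the diol configuration into the trans-dibromide in which each bromine is cis to the neighbouring bromovinyl carbon; the electron-poor flanking carbons disfavour ionisation.

Step 15
Reactants: 21 the bis-silyl tetrabromide
Product: 22 (5S,6S,11R,12R)-4,10,11,12-tetrabromo-3-[(1S)-1-hydroxybutyl]-9-[(1R)-1-hydroxybutyl]-1,7-dioxadispiro[4.0.4.2]dodeca-3,9-diene-2,8-dione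
Conditions: HF·pyridine, THF, 0 °C to rt
Reagents that add atoms: none
Why: acidic fluoride cleaves the two silyl ethers without base, so neither HBr elimination nor attack on the bromobutenolides is expected.

Step 16
Reactants: 22 the side-chain diol
Product: 23 (5S,6S,11R,12R)-4,10,11,12-tetrabromo-3-[(1S)-1-acetoxybutyl]-9-[(1R)-1-acetoxybutyl]-1,7-dioxadispiro[4.0.4.2]dodeca-3,9-diene-2,8-dione (target)
Conditions: Ac2O, Sc(OTf)3 (2 mol %), MeCN, 0 °C
Reagents that add atoms: acetic anhydride, CC(=O)OC(C)=O
Why: Lewis-acid-catalysed acetylation of the two secondary alcohols avoids nucleophilic amines and touches no stereocentre.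

**Compound list**

1 | ethyl but-2-ynoate | CC#CC(=O)OCC | starting material
2 | butanal | CCCC=O | starting material
3 | ethyl 2-(1-hydroxybutyl)buta-2,3-dienoate (racemic) | CCCC(O)C(=C=C)C(=O)OCC | intermediate
4 | 2-(1-hydroxybutyl)buta-2,3-dienoic acid (racemic) | CCCC(O)C(=C=C)C(O)=O | intermediate
5 | 4-bromo-3-(1-hydroxybutyl)furan-2(5H)-one (racemic) | CCCC(O)C1=C(Br)COC1=O | intermediate
6 | 4-bromo-3-[(1S)-1-hydroxybutyl]furan-2(5H)-one | CCC[C@H](O)C1=C(Br)COC1=O | intermediate
7 | (1R)-1-(4-bromo-2-oxo-2,5-dihydrofuran-3-yl)butyl acetate | CCC[C@@H](OC(C)=O)C1=C(Br)COC1=O | intermediate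
8 | 4-bromo-3-[(1R)-1-hydroxybutyl]furan-2(5H)-one | CCC[C@@H](O)C1=C(Br)COC1=O | intermediate
9 | 4-bromo-3-[(1S)-1-(tert-butyldimethylsilyloxy)butyl]furan-2(5H)-one | CCC[C@H](O[Si](C)(C)C(C)(C)C)C1=C(Br)COC1=O | intermediate
10 | 4-bromo-3-[(1R)-1-(tert-butyldimethylsilyloxy)butyl]furan-2(5H)-one | CCC[C@@H](O[Si](C)(C)C(C)(C)C)C1=C(Br)COC1=O | intermediate
11 | 4-bromo-3-[(1S)-1-(tert-butyldimethylsilyloxy)butyl]-2-(trimethylsilyloxy)furan (not isolated) | CCC[C@H](O[Si](C)(C)C(C)(C)C)c1c(Br)coc1O[Si](C)(C)C | intermediate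
12 | 4,5-dibromo-3-[(1S)-1-(tert-butyldimethylsilyloxy)butyl]furan-2(5H)-one (C5 epimers) | CCC[C@H](O[Si](C)(C)C(C)(C)C)C1=C(Br)C(Br)OC1=O | intermediate
13 | 4-bromo-3-[(1R)-1-(tert-butyldimethylsilyloxy)butyl]-2-(trimethylsilyloxy)furan | CCC[C@@H](O[Si](C)(C)C(C)(C)C)c1c(Br)coc1O[Si](C)(C)C | intermediate
14 | 3,3'-dibromo-4-[(1S)-1-(tert-butyldimethylsilyloxy)butyl]-4'-[(1R)-1-(tert-butyldimethylsilyloxy)butyl]-2H,2'H-[2,2'-bifuran]-5,5'-dione (mixture at C2/C2') | CCC[C@H](O[Si](C)(C)C(C)(C)C)C1=C(Br)C(OC1=O)C1OC(=O)C([C@@H](CCC)O[Si](C)(C)C(C)(C)C)=C1Br | intermediate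
15 | meso 3,3'-dibromo-4-[(1S)-1-(tert-butyldimethylsilyloxy)butyl]-4'-[(1R)-1-(tert-butyldimethylsilyloxy)butyl]-5,5'-bis(trimethylsilyloxy)-2,2'-bifuran | CCC[C@H](O[Si](C)(C)C(C)(C)C)c1c(Br)c(oc1O[Si](C)(C)C)-c1oc(O[Si](C)(C)C)c([C@@H](CCC)O[Si](C)(C)C(C)(C)C)c1Br | intermediate
16 | glyoxal (anhydrous monomer) | O=CC=O | starting material
17 | mono-adduct (not isolated): 4-bromobutenolide of the (S) half whose quaternary C5 carries the CH(OSiMe3)CHO unit and the intact 2-silyloxyfuran of the (R) half, configured as in 19 | CCC[C@H](O[Si](C)(C)C(C)(C)C)C1=C(Br)[C@@](OC1=O)([C@H](O[Si](C)(C)C)C=O)c1oc(O[Si](C)(C)C)c([C@@H](CCC)O[Si](C)(C)C(C)(C)C)c1Br | intermediate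
18 | 11,12-bis(trimethylsilyl) ether of 19 (not isolated) | CCC[C@H](O[Si](C)(C)C(C)(C)C)C1=C(Br)[C@@]2(OC1=O)[C@H](O[Si](C)(C)C)[C@@H](O[Si](C)(C)C)[C@@]21OC(=O)C([C@@H](CCC)O[Si](C)(C)C(C)(C)C)=C1Br | intermediate
19 | (5R,6R,11R,12R)-4,10-dibromo-11,12-dihydroxy-3-[(1S)-1-(tert-butyldimethylsilyloxy)butyl]-9-[(1R)-1-(tert-butyldimethylsilyloxy)butyl]-1,7-dioxadispiro[4.0.4.2]dodeca-3,9-diene-2,8-dione (trans-diol, each OH cis to the lactone oxygen of the adjacent spiro carbon) | CCC[C@H](O[Si](C)(C)C(C)(C)C)C1=C(Br)[C@@]2(OC1=O)[C@H](O)[C@@H](O)[C@@]21OC(=O)C([C@@H](CCC)O[Si](C)(C)C(C)(C)C)=C1Br | intermediate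
20 | (5R,6R,11R,12R)-11,12-bis(trifluoromethanesulfonate) of 19 | CCC[C@H](O[Si](C)(C)C(C)(C)C)C1=C(Br)[C@@]2(OC1=O)[C@H](OS(=O)(=O)C(F)(F)F)[C@@H](OS(=O)(=O)C(F)(F)F)[C@@]21OC(=O)C([C@@H](CCC)O[Si](C)(C)C(C)(C)C)=C1Br | intermediate
21 | (5S,6S,11R,12R)-4,10,11,12-tetrabromo-3-[(1S)-1-(tert-butyldimethylsilyloxy)butyl]-9-[(1R)-1-(tert-butyldimethylsilyloxy)butyl]-1,7-dioxadispiro[4.0.4.2]dodeca-3,9-diene-2,8-dione | CCC[C@H](O[Si](C)(C)C(C)(C)C)C1=C(Br)[C@@]2(OC1=O)[C@@H](Br)[C@H](Br)[C@@]21OC(=O)C([C@@H](CCC)O[Si](C)(C)C(C)(C)C)=C1Br | intermediate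
22 | (5S,6S,11R,12R)-4,10,11,12-tetrabromo-3-[(1S)-1-hydroxybutyl]-9-[(1R)-1-hydroxybutyl]-1,7-dioxadispiro[4.0.4.2]dodeca-3,9-diene-2,8-dione | CCC[C@H](O)C1=C(Br)[C@@]2(OC1=O)[C@@H](Br)[C@H](Br)[C@@]21OC(=O)C([C@@H](CCC)O)=C1Br | intermediate
23 | (5S,6S,11R,12R)-4,10,11,12-tetrabromo-3-[(1S)-1-acetoxybutyl]-9-[(1R)-1-acetoxybutyl]-1,7-dioxadispiro[4.0.4.2]dodeca-3,9-diene-2,8-dione | CCC[C@H](OC(C)=O)C1=C(Br)[C@@]2(OC1=O)[C@@H](Br)[C@H](Br)[C@@]21OC(=O)C([C@@H](CCC)OC(C)=O)=C1Br | target

**Step count**

Total: 16 steps. Longest linear sequence: 14 steps (1 → 3 → 4 → 5 → 7 → 8 → 10 → 13 → 14 → 15 → 19 → 20 → 21 → 22 → 23).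

**Steps most likely to fail**

Step 12 (proposed new method). The bifuran may be consumed by one-electron oxidation, the mono-adduct may be intercepted by a second glyoxal or a second bifuran before the 4-exo closure, the closure may revert before silyl transfer, or facial selection on the meso substrate may be poor. The fallback sets out from 15 and returns at 21, bypassing steps 13 and 14. Oxidation of 15 with DDQ (CH2Cl2, −78 °C) would give the (E)-3,3'-dibromo-4,4'-bis[1-(tert-butyldimethylsilyloxy)butyl]-[2,2'-bifuranylidene]-5,5'-dione F1. Irradiation of F1 (366 nm) in acetylene-saturated CH2Cl2 at −60 °C (enone–alkyne (2+2) photocycloaddition across the central C=C) would give the racemic 4,10-dibromo-dispiro cyclobutene (1,7-dioxadispiro[4.0.4.2]dodeca-3,9,11-triene-2,8-dione) F2. Anti-addition of Br2 (CH2Cl2, −78 °C, dark) to the cyclobutene should give 21 as the racemate beside the other trans-dibromide; chromatography and separation of the enantiomers on a chiral stationary phase then deliver 21.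

Step 14. Substitution at the neopentyl-type cyclobutyl carbons may be too slow, so that elimination from the cis-bromo triflate formed after the first displacement, or ionisation with ring contraction, takes over. The fallback sets out from 19 and returns at 21 without any SN2 at these carbons. 19 would be acylated with 1,1'-thiocarbonyldiimidazole (toluene, 60 °C) to the 11,12-bis(imidazole-1-carbothioate) F3. Radical deoxygenative elimination of this vicinal bis(thiocarbonate) (Bu3SnH, AIBN, toluene, 80 °C) would give the enantiopure (5R,6R)-cyclobutene F4. Anti-bromination with Br2 (CH2Cl2, −78 °C) then gives 21 and its trans-diastereomer, to be separated by chromatography.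

Step 10. Bromine transfer between the two partners may scramble them and lead to homo-coupled material, or the bromide may ionise without C–C bond formation at the two hindered γ-carbons. The fallback sets out from 9 and 10 and returns at 14. 9 would be enolised with i-Pr2Si(OTf)2 and Et3N (CH2Cl2, −78 °C) to the furyloxy(diisopropyl)silyl triflate F5. Addition of 10 and more Et3N would give the unsymmetrical bis(furyloxy)diisopropylsilane F6. Oxidation with (NH4)2Ce(NO3)6 and NaHCO3 in MeCN at −20 °C (silicon-tethered oxidative coupling of a bis-enol ether) should join the two γ-carbons within the tether and give 14 after loss of the silicon bridge.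

**Further compounds**

F1 | step 12 | (E)-3,3'-dibromo-4-[(1S)-1-(tert-butyldimethylsilyloxy)butyl]-4'-[(1R)-1-(tert-butyldimethylsilyloxy)butyl]-[2,2'-bifuranylidene]-5,5'-dione | CCC[C@H](O[Si](C)(C)C(C)(C)C)C1=C(Br)/C(OC1=O)=C2\OC(=O)C([C@@H](CCC)O[Si](C)(C)C(C)(C)C)=C2Br
F2 | step 12 | racemic 4,10-dibromo-3-[(1S)-1-(tert-butyldimethylsilyloxy)butyl]-9-[(1R)-1-(tert-butyldimethylsilyloxy)butyl]-1,7-dioxadispiro[4.0.4.2]dodeca-3,9,11-triene-2,8-dione (lactone oxygens trans; one enantiomer drawn) | CCC[C@H](O[Si](C)(C)C(C)(C)C)C1=C(Br)[C@@]2(OC1=O)C=C[C@@]21OC(=O)C([C@@H](CCC)O[Si](C)(C)C(C)(C)C)=C1Br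
F3 | step 14 | 11,12-bis(imidazole-1-carbothioate) of 19 | CCC[C@H](O[Si](C)(C)C(C)(C)C)C1=C(Br)[C@@]2(OC1=O)[C@H](OC(=S)n3ccnc3)[C@@H](OC(=S)n4ccnc4)[C@@]21OC(=O)C([C@@H](CCC)O[Si](C)(C)C(C)(C)C)=C1Br
F4 | step 14 | (5R,6R)-4,10-dibromo-3-[(1S)-1-(tert-butyldimethylsilyloxy)butyl]-9-[(1R)-1-(tert-butyldimethylsilyloxy)butyl]-1,7-dioxadispiro[4.0.4.2]dodeca-3,9,11-triene-2,8-dione (single enantiomer) | CCC[C@H](O[Si](C)(C)C(C)(C)C)C1=C(Br)[C@@]2(OC1=O)C=C[C@@]21OC(=O)C([C@@H](CCC)O[Si](C)(C)C(C)(C)C)=C1Br
F5 | step 10 | [4-bromo-3-[(1S)-1-(tert-butyldimethylsilyloxy)butyl]furan-2-yl]oxy(diisopropyl)silyl triflate | CCC[C@H](O[Si](C)(C)C(C)(C)C)c1c(Br)coc1O[Si](C(C)C)(C(C)C)OS(=O)(=O)C(F)(F)F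
F6 | step 10 | [4-bromo-3-[(1S)-1-(tert-butyldimethylsilyloxy)butyl]furan-2-yl]oxy-[4-bromo-3-[(1R)-1-(tert-butyldimethylsilyloxy)butyl]furan-2-yl]oxy-diisopropylsilane | CCC[C@H](O[Si](C)(C)C(C)(C)C)c1c(Br)coc1O[Si](C(C)C)(C(C)C)Oc1occ(Br)c1[C@@H](CCC)O[Si](C)(C)C(C)(C)C
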